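All constants are invented; what happens was integrated by code.

Two questions stand on this flask, one on chain length and one on how much free monomer has gone.

free monomer 0.050 M; protic impurity 0.0150 M; initiator 2.5 mM; stray impurity 2.1 mM; time 10 s

    free monomer + initiator → living end + monomer in chains (k1 = 7.3 M⁻¹ s⁻¹)
    free monomer + living end → monomer in chains + living end, rate k2*[living end]*[free monomer] (k2 = 44 M⁻¹ s⁻¹)
    initiator + stray impurity → spent initiator (k3 = 13000 M⁻¹ s⁻¹)
    protic impurity + free monomer → quenched substrate (k4 = 4.5 M⁻¹ s⁻¹)
    free monomer → uncatalysed product (k5 = 0.041 s⁻¹)

1. average number of monomer units in a chain (chains begun, living or dead) at 10 s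
2. part of the free monomer that has reacted at 10 s

- the average divides the monomer in chains by the number of chains begun, living and dead together
- run time (flask): 10 s

1. I start with the initiator. At the start in this flask, the stray impurity uses it 75 times as fast as free monomer does. So I count [living end] as the charge difference, 0.400 mM.

2. I follow one free monomer molecule to its fork, where each branch is pseudo-first-order. A living end takes it at 0.0176 s⁻¹, protic impurity at 0.0675 s⁻¹, and the uncatalysed step at 0.041 s⁻¹.

3. I fold these into one number, 0.140. This is the chain share, the chance that a reacting free monomer molecule enters a chain.

4. The branches sum to 0.126 s⁻¹. Held for 10 s, that gives c of 71.7%. Then dp is the chain share times the monomer reacted, per chain: 12.5.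

5. One number is not enough. By step 4 alone, with free monomer held at its charge, protic impurity has a half-life of 3.1 s, shorter than the run, and at its charge its branch is larger than my chain branch. So the sum falls, and my c stands high. The share has two drifts: the protic branch fades, which raises it, while chains need about 1.90 s to start, which lowers it early. I keep 0.140 for the share.

The forecast gives 11.3 and 58%: “The initiator is first titrated by the stray impurity”.

This flask gives dp 11.4 and c 58.0% at 10 s, so my c stood 14 percentage points high. Monomer in chains is 8.37% of the free monomer charged, a share of 0.144 of what reacted, against my chain share of 0.140. For the neighbour flask with 0.025 M of protic impurity, the same fold gives 0.103. That flask reaches c 66.9% with 7.15% in chains, a share of 0.107.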